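**Retrosynthetic overview**

1. Labdane numbering is used (ring A: C1–C5 and C10; ring B: C5–C10; side chain C11–C16; C17 on C8, C18/C19 on C4, C20 on C10). The late stage (O-acetylation, desilylation, C19 ester cleavage) leads back to ester 22, and C7 deoxygenation leads back to the 7-oxo-8-ene 20.
2. Key disconnection (retro-Robinson, both rings at once): 20 ⇒ open-chain keto enone 18. Forward, C5–C10 is made by intramolecular Michael addition (closes ring A first) and C8=C9 by aldol condensation (then closes ring B).
3. Enabling feature: ring B holds the tetrasubstituted C8=C9 alkene next to the C7 methylene. With C7 carried as a ketone, ring B is a 2-methylcyclohex-2-enone in which C8=C9 is an aldol bond and the ring-fusion bond C5–C10 (C5 β to C7, C10 α to the C9 carbonyl) is a Michael bond shared by rings A and B. Quaternary C4 blocks γ-enolisation of the acceptor and relays its configuration to C5 and C10.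
4. 18 ⇒ C1–C10 alkylation of the side-chain β-keto ester 14 (from prenol and allyl acetoacetate) with chloro enone 7; 7 ⇒ Horner–Wadsworth–Emmons olefination of α-formyl ester 5 ⇒ enantioselective desymmetrisation of malonate 3.

Key step: step 12

Assumption: the sense of the desymmetrisation in step 2 is not known in advance for 3, so the ligand antipode that gives (S)-4 is used (both antipodes are accessible).

**Route**

Step 1
Reactants: 1 dimethyl 2-methylmalonate; 2 1-bromo-3-chloropropane
Product: 3 dimethyl 2-(3-chloropropyl)-2-methylmalonate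
Conditions: NaH, THF/DMF, 0 °C; then 2, rt
Reagents that add atoms: none
Why: Malonate alkylation (SN2) in which the sodium enolate of 1 displaces bromide, the better leaving group, so the chloride is kept; 3 is prochiral.

Step 2
Reactants: 3 dimethyl 2-(3-chloropropyl)-2-methylmalonate
Product: 4 methyl (2S)-5-chloro-2-(hydroxymethyl)-2-methylpentanoate
Conditions: Et2Zn (10 mol %), chiral pipecolinol-derived tetradentate aminophenol ligand (5 mol %), (EtO)3SiH, THF, 0 °C to rt; then NH4F, MeOH
Reagents that add atoms: none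
Why: Zinc-catalysed asymmetric hydrosilylation of one of the two enantiotopic ester groups of an α,α-disubstituted malonate (desymmetrising partial reduction), in which the chiral dinuclear zinc hydride selects one ester and so sets the quaternary C4 stereocentre as (S); the chloride and the second ester are untouched.

Step 3
Reactants: 4 methyl (2S)-5-chloro-2-(hydroxymethyl)-2-methylpentanoate
Product: 5 methyl (2S)-5-chloro-2-formyl-2-methylpentanoate
Conditions: Dess–Martin periodinane, CH2Cl2, 0 °C to rt
Reagents that add atoms: none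
Why: Dess–Martin oxidation of a neopentyl primary alcohol; the aldehyde has no α-hydrogen, so the stereocentre cannot epimerise.

Step 4
Reactants: 5 methyl (2S)-5-chloro-2-formyl-2-methylpentanoate; 6 dimethyl (2-oxobutyl)phosphonate
Product: 7 methyl (2S,3E)-2-(3-chloropropyl)-2-methyl-5-oxohept-3-enoate
Conditions: LiCl, DBU, MeCN, 0 °C to rt
Reagents that add atoms: none
Why: Horner–Wadsworth–Emmons olefination under Masamune–Roush conditions should give the (E)-enone (C5=C6–C7(=O)–C8–C17); the non-nucleophilic base avoids retro-Claisen deformylation of the α-formyl ester and the stereocentre is not touched.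

Step 5
Reactants: 8 3-methylbut-2-en-1-ol (prenol)
Product: 9 tert-butyl[(3-methylbut-2-en-1-yl)oxy]diphenylsilane
Conditions: TBDPSCl, imidazole, DMF, rt
Reagents that add atoms: tert-butyl(chloro)diphenylsilane, CC(C)(C)[Si](Cl)(c1ccccc1)c1ccccc1
Why: Silylation of the primary allylic alcohol (future C15–O) as an ether robust enough for the later base, Lewis acid and thiolate steps.

Step 6
Reactants: 9 tert-butyl[(3-methylbut-2-en-1-yl)oxy]diphenylsilane
Product: 10 (2E)-4-[(tert-butyldiphenylsilyl)oxy]-2-methylbut-2-en-1-ol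
Conditions: SeO2 (cat.), t-BuOOH, salicylic acid (cat.), CH2Cl2, 0 °C to rt
Reagents that add atoms: tert-butyl hydroperoxide, CC(C)(C)OO (oxygen source, transferred by way of SeO2, O=[Se]=O)
Why: Riley allylic oxidation (ene reaction, then [2,3]-sigmatropic shift) oxidises the (E)-methyl group of the trisubstituted alkene selectively, which sets the (E)-geometry of the future C13=C14 alkene.

Step 7
Reactants: 10 (2E)-4-[(tert-butyldiphenylsilyl)oxy]-2-methylbut-2-en-1-ol
Product: 11 {[(2E)-4-bromo-3-methylbut-2-en-1-yl]oxy}(tert-butyl)diphenylsilane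
Conditions: CBr4, PPh3, CH2Cl2, 0 °C
Reagents that add atoms: tetrabromomethane, BrC(Br)(Br)Br
Why: Appel bromination of the primary allylic alcohol under neutral conditions, without allylic transposition or loss of alkene geometry.

Step 8
Reactants: 12 prop-2-en-1-yl 3-oxobutanoate (allyl acetoacetate)
Product: 13 prop-2-en-1-yl 2-methyl-3-oxobutanoate (racemic)
Conditions: K2CO3, MeI, acetone, reflux
Reagents that add atoms: iodomethane, CI
Why: C-Methylation of the β-keto ester through its potassium enolate installs the future C20 methyl on C10; the racemic centre is of no consequence.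

Step 9
Reactants: 13 prop-2-en-1-yl 2-methyl-3-oxobutanoate; 11 {[(2E)-4-bromo-3-methylbut-2-en-1-yl]oxy}(tert-butyl)diphenylsilane
Product: 14 prop-2-en-1-yl (6E)-8-[(tert-butyldiphenylsilyl)oxy]-2,6-dimethyl-3-oxooct-6-enoate (racemic at C2, the future C10)
Conditions: NaH, THF, 0 °C; n-BuLi, −20 °C; then 11, −20 to 0 °C; aq. NH4Cl
Reagents that add atoms: none
Why: γ-Alkylation of the β-keto ester dianion, whose terminal carbon is the more reactive, joins C11 to C12 by SN2 at the primary allylic bromide with retention of the (E)-alkene; the temperature stays at or below 0 °C to avoid the dianionic Carroll rearrangement of the allyl ester.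

Step 10
Reactants: 14 prop-2-en-1-yl (6E)-8-[(tert-butyldiphenylsilyl)oxy]-2,6-dimethyl-3-oxooct-6-enoate; 7 methyl (2S,3E)-2-(3-chloropropyl)-2-methyl-5-oxohept-3-enoate
Product: 16 1-methyl 7-(prop-2-en-1-yl) (2S)-6-{(4E)-6-[(tert-butyldiphenylsilyl)oxy]-4-methylhex-4-enoyl}-2,6-dimethyl-2-[(1E)-3-oxopent-1-en-1-yl]heptanedioate (both C6 epimers), via iodide 15 (not isolated)
Conditions: K2CO3, NaI, DMF, 50 °C
Reagents that add atoms: none
Why: Finkelstein exchange in the flask, then C-alkylation of the α-methyl β-keto ester enolate by the primary iodide, forms the C1–C10 bond; the neopentyl β-carbon of the enone is too hindered for intermolecular Michael addition, and the new centre (C10) is planarised later.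

Step 11
Reactants: 16 1-methyl 7-(prop-2-en-1-yl) (2S)-6-{(4E)-6-[(tert-butyldiphenylsilyl)oxy]-4-methylhex-4-enoyl}-2,6-dimethyl-2-[(1E)-3-oxopent-1-en-1-yl]heptanedioate
Product: 18 methyl (2S,10E)-12-[(tert-butyldiphenylsilyl)oxy]-2,6,10-trimethyl-7-oxo-2-[(1E)-3-oxopent-1-en-1-yl]dodec-10-enoate (both C6 epimers), via β-keto acid 17 (not isolated)
Conditions: Pd(OAc)2 (3 mol %), PPh3 (12 mol %), HCO2H, Et3N, THF, 25 to 40 °C
Reagents that add atoms: none
Why: Palladium-catalysed hydrogenolysis of the allyl ester by formate (through a π-allylpalladium formate) frees the β-keto acid, which decarboxylates under these neutral conditions to the C10–H ketone; the methyl ester, the enone and the silyl ether should be inert.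

Step 12
Reactants: 18 methyl (2S,10E)-12-[(tert-butyldiphenylsilyl)oxy]-2,6,10-trimethyl-7-oxo-2-[(1E)-3-oxopent-1-en-1-yl]dodec-10-enoate
Product: 20 methyl (1S,4aS,8aR)-5-{(3E)-5-[(tert-butyldiphenylsilyl)oxy]-3-methylpent-3-en-1-yl}-1,4a,6-trimethyl-7-oxo-1,2,3,4,4a,7,8,8a-octahydronaphthalene-1-carboxylate, via Michael adduct 19 (not isolated)
Conditions: KOt-Bu (0.2 equiv), PhMe/t-BuOH (10:1), −20 to 0 °C; then AcOH, pyrrolidine, reflux, Dean–Stark; aq. AcOH/NaOAc work-up
Reagents that add atoms: none
Why: Under catalytic KOt-Bu the ketone enolates equilibrate, but only the C10 enolate can close a six-membered ring, so it adds to C5 of the (E)-enone in a 6-(enolexo)-exo-trig intramolecular Michael addition that forms C5–C10 and ring A (closest known type: base-mediated intramolecular Michael cyclisation of keto enones, the first half of a Robinson annulation); quaternary C4 excludes γ-deprotonation of the acceptor, and both C10 epimers of 18 converge because C10 is planar in the enolate. After neutralisation, pyrrolidine condenses with the unhindered C7 ethyl ketone of 19 and the C7=C8 enamine attacks the C9 carbonyl in a 6-(enolendo)-exo-trig aldol addition; loss of water and hydrolysis of the dienamine give the C8=C9 enone and ring B (the second half of the Robinson annulation, as in amine-mediated cyclisations of 1,5-diketones). C5 and C10 are both set in the Michael step through a chair transition state in which the enone arm at C5 and the bulky enolate unit at C10 are pseudo-equatorial, so that H5 and the C10 methyl end up trans (trans-decalin). The enone face is chosen by C4: the chair that puts the planar ester, and not the C4 methyl, in the axial site syn to the axial C10 methyl has the smaller 1,3-diaxial penalty, which places CO2Me cis to the C10 methyl as in the target. Three selectivities are needed: Michael regiochemistry (secured by ring size), aldol regiochemistry C8→C9 over C11→C7 (secured by the amine stage, because the neopentyl C9 ketone forms an enamine far more slowly than the C7 ketone, and by keeping the alkoxide stage cold so that no ketol dehydrates), and diastereofacial control (secured by the C4 stereocentre).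

Step 13
Reactants: 20 methyl (1S,4aS,8aR)-5-{(3E)-5-[(tert-butyldiphenylsilyl)oxy]-3-methylpent-3-en-1-yl}-1,4a,6-trimethyl-7-oxo-1,2,3,4,4a,7,8,8a-octahydronaphthalene-1-carboxylate
Product: 21 methyl (1S,4aS,8aR)-5-{(3E)-5-[(tert-butyldiphenylsilyl)oxy]-3-methylpent-3-en-1-yl}-7-hydroxy-1,4a,6-trimethyl-1,2,3,4,4a,7,8,8a-octahydronaphthalene-1-carboxylate (C7 epimers, both used)
Conditions: NaBH4, CeCl3·7H2O, MeOH, −40 to 0 °C
Reagents that add atoms: none
Why: Luche reduction adds hydride 1,2 to the enone carbonyl and leaves the ester alone; the C7 configuration is irrelevant because C7 becomes CH2 in step 14.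

Step 14
Reactants: 21 methyl (1S,4aS,8aR)-5-{(3E)-5-[(tert-butyldiphenylsilyl)oxy]-3-methylpent-3-en-1-yl}-7-hydroxy-1,4a,6-trimethyl-1,2,3,4,4a,7,8,8a-octahydronaphthalene-1-carboxylate
Product: 22 methyl (1S,4aS,8aR)-5-{(3E)-5-[(tert-butyldiphenylsilyl)oxy]-3-methylpent-3-en-1-yl}-1,4a,6-trimethyl-1,2,3,4,4a,7,8,8a-octahydronaphthalene-1-carboxylate
Conditions: Et3SiH (5 equiv), BF3·OEt2, CH2Cl2, −78 to −30 °C
Reagents that add atoms: none
Why: Ionic hydrogenation, in which BF3 ionises the ring allylic alcohol to the C7–C8–C9 allyl cation and Et3SiH delivers hydride to the less hindered secondary terminus C7, should leave the tetrasubstituted C8=C9 alkene in place; the primary silyl ether and the ester should survive at low temperature.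

Step 15
Reactants: 22 methyl (1S,4aS,8aR)-5-{(3E)-5-[(tert-butyldiphenylsilyl)oxy]-3-methylpent-3-en-1-yl}-1,4a,6-trimethyl-1,2,3,4,4a,7,8,8a-octahydronaphthalene-1-carboxylate
Product: 23 (1S,4aS,8aR)-5-{(3E)-5-[(tert-butyldiphenylsilyl)oxy]-3-methylpent-3-en-1-yl}-1,4a,6-trimethyl-1,2,3,4,4a,7,8,8a-octahydronaphthalene-1-carboxylic acid
Conditions: NaSEt, DMF, 90 °C; then aq. HCl to pH 3
Reagents that add atoms: none
Why: SN2 demethylation by thiolate at the methyl carbon cleaves the hindered axial ester, whose carbonyl is shielded against acyl attack; the silyl ether and both alkenes are inert.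

Step 16
Reactants: 23 (1S,4aS,8aR)-5-{(3E)-5-[(tert-butyldiphenylsilyl)oxy]-3-methylpent-3-en-1-yl}-1,4a,6-trimethyl-1,2,3,4,4a,7,8,8a-octahydronaphthalene-1-carboxylic acid
Product: 24 (1S,4aS,8aR)-5-[(3E)-5-hydroxy-3-methylpent-3-en-1-yl]-1,4a,6-trimethyl-1,2,3,4,4a,7,8,8a-octahydronaphthalene-1-carboxylic acid
Conditions: Bu4NF (3 equiv), THF, rt; aq. NH4Cl
Reagents that add atoms: none
Why: Fluoride cleavage of the silyl ether; nothing else in the molecule responds to fluoride.

Step 17
Reactants: 24 (1S,4aS,8aR)-5-[(3E)-5-hydroxy-3-methylpent-3-en-1-yl]-1,4a,6-trimethyl-1,2,3,4,4a,7,8,8a-octahydronaphthalene-1-carboxylic acid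
Product: 25 (1S,4aS,8aR)-5-[(3E)-5-acetoxy-3-methylpent-3-en-1-yl]-1,4a,6-trimethyl-1,2,3,4,4a,7,8,8a-octahydronaphthalene-1-carboxylic acid (CNP0326733.1)
Conditions: Ac2O, pyridine, DMAP (cat.), CH2Cl2, 0 °C to rt; aq. NaHCO3, then pH 3
Reagents that add atoms: acetic anhydride, CC(=O)OC(C)=O
Why: Acetylation of the primary allylic alcohol; any mixed anhydride at the hindered C19 acid is hydrolysed at its acetyl carbonyl in the aqueous work-up, which returns the free acid.

**Compound list**

1 | dimethyl 2-methylmalonate | COC(=O)C(C)C(=O)OC | starting material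
2 | 1-bromo-3-chloropropane | ClCCCBr | starting material
3 | dimethyl 2-(3-chloropropyl)-2-methylmalonate | COC(=O)C(C)(CCCCl)C(=O)OC | intermediate
4 | methyl (2S)-5-chloro-2-(hydroxymethyl)-2-methylpentanoate | COC(=O)[C@](C)(CO)CCCCl | intermediate
5 | methyl (2S)-5-chloro-2-formyl-2-methylpentanoate | COC(=O)[C@](C)(C=O)CCCCl | intermediate
6 | dimethyl (2-oxobutyl)phosphonate | CCC(=O)CP(=O)(OC)OC | starting material
7 | methyl (2S,3E)-2-(3-chloropropyl)-2-methyl-5-oxohept-3-enoate | COC(=O)[C@](C)(/C=C/C(=O)CC)CCCCl | intermediate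
8 | 3-methylbut-2-en-1-ol (prenol) | CC(C)=CCO | starting material
9 | tert-butyl[(3-methylbut-2-en-1-yl)oxy]diphenylsilane | CC(C)=CCO[Si](c1ccccc1)(c1ccccc1)C(C)(C)C | intermediate
10 | (2E)-4-[(tert-butyldiphenylsilyl)oxy]-2-methylbut-2-en-1-ol | OC/C(C)=C/CO[Si](c1ccccc1)(c1ccccc1)C(C)(C)C | intermediate
11 | {[(2E)-4-bromo-3-methylbut-2-en-1-yl]oxy}(tert-butyl)diphenylsilane | BrC/C(C)=C/CO[Si](c1ccccc1)(c1ccccc1)C(C)(C)C | intermediate
12 | prop-2-en-1-yl 3-oxobutanoate (allyl acetoacetate) | CC(=O)CC(=O)OCC=C | starting material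
13 | prop-2-en-1-yl 2-methyl-3-oxobutanoate (racemic) | CC(=O)C(C)C(=O)OCC=C | intermediate
14 | prop-2-en-1-yl (6E)-8-[(tert-butyldiphenylsilyl)oxy]-2,6-dimethyl-3-oxooct-6-enoate (racemic at C2) | C=CCOC(=O)C(C)C(=O)CC/C(C)=C/CO[Si](c1ccccc1)(c1ccccc1)C(C)(C)C | intermediate
15 | methyl (2S,3E)-2-(3-iodopropyl)-2-methyl-5-oxohept-3-enoate | COC(=O)[C@](C)(/C=C/C(=O)CC)CCCI | intermediate (not isolated)
16 | 1-methyl 7-(prop-2-en-1-yl) (2S)-6-{(4E)-6-[(tert-butyldiphenylsilyl)oxy]-4-methylhex-4-enoyl}-2,6-dimethyl-2-[(1E)-3-oxopent-1-en-1-yl]heptanedioate (both C6 epimers; C6 is the future C10) | C=CCOC(=O)C(C)(CCC[C@@](C)(/C=C/C(=O)CC)C(=O)OC)C(=O)CC/C(C)=C/CO[Si](c1ccccc1)(c1ccccc1)C(C)(C)C | intermediate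
17 | β-keto acid of 16: (6S)-2-{(4E)-6-[(tert-butyldiphenylsilyl)oxy]-4-methylhex-4-enoyl}-7-methoxy-2,6-dimethyl-7-oxo-6-[(1E)-3-oxopent-1-en-1-yl]heptanoic acid (both C2 epimers) | OC(=O)C(C)(CCC[C@@](C)(/C=C/C(=O)CC)C(=O)OC)C(=O)CC/C(C)=C/CO[Si](c1ccccc1)(c1ccccc1)C(C)(C)C | intermediate (not isolated)
18 | methyl (2S,10E)-12-[(tert-butyldiphenylsilyl)oxy]-2,6,10-trimethyl-7-oxo-2-[(1E)-3-oxopent-1-en-1-yl]dodec-10-enoate (both C6 epimers; C6 is the future C10) | CC(CCC[C@@](C)(/C=C/C(=O)CC)C(=O)OC)C(=O)CC/C(C)=C/CO[Si](c1ccccc1)(c1ccccc1)C(C)(C)C | intermediate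
19 | methyl (1S,2R,3S)-3-{(4E)-6-[(tert-butyldiphenylsilyl)oxy]-4-methylhex-4-enoyl}-1,3-dimethyl-2-(2-oxobutyl)cyclohexane-1-carboxylate | CCC(=O)C[C@H]1[C@@](C)(C(=O)OC)CCC[C@]1(C)C(=O)CC/C(C)=C/CO[Si](c1ccccc1)(c1ccccc1)C(C)(C)C | intermediate (not isolated)
20 | methyl (1S,4aS,8aR)-5-{(3E)-5-[(tert-butyldiphenylsilyl)oxy]-3-methylpent-3-en-1-yl}-1,4a,6-trimethyl-7-oxo-1,2,3,4,4a,7,8,8a-octahydronaphthalene-1-carboxylate | CC(C)(C)[Si](c1ccccc1)(c1ccccc1)OC/C=C(\C)CCC1=C(C)C(=O)C[C@H]2[C@@](C)(C(=O)OC)CCC[C@]12C | intermediate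
21 | methyl (1S,4aS,8aR)-5-{(3E)-5-[(tert-butyldiphenylsilyl)oxy]-3-methylpent-3-en-1-yl}-7-hydroxy-1,4a,6-trimethyl-1,2,3,4,4a,7,8,8a-octahydronaphthalene-1-carboxylate (C7 epimers) | CC(C)(C)[Si](c1ccccc1)(c1ccccc1)OC/C=C(\C)CCC1=C(C)C(O)C[C@H]2[C@@](C)(C(=O)OC)CCC[C@]12C | intermediate
22 | methyl (1S,4aS,8aR)-5-{(3E)-5-[(tert-butyldiphenylsilyl)oxy]-3-methylpent-3-en-1-yl}-1,4a,6-trimethyl-1,2,3,4,4a,7,8,8a-octahydronaphthalene-1-carboxylate | CC(C)(C)[Si](c1ccccc1)(c1ccccc1)OC/C=C(\C)CCC1=C(C)CC[C@H]2[C@@](C)(C(=O)OC)CCC[C@]12C | intermediate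
23 | (1S,4aS,8aR)-5-{(3E)-5-[(tert-butyldiphenylsilyl)oxy]-3-methylpent-3-en-1-yl}-1,4a,6-trimethyl-1,2,3,4,4a,7,8,8a-octahydronaphthalene-1-carboxylic acid | CC(C)(C)[Si](c1ccccc1)(c1ccccc1)OC/C=C(\C)CCC1=C(C)CC[C@H]2[C@@](C)(C(=O)O)CCC[C@]12C | intermediate
24 | (1S,4aS,8aR)-5-[(3E)-5-hydroxy-3-methylpent-3-en-1-yl]-1,4a,6-trimethyl-1,2,3,4,4a,7,8,8a-octahydronaphthalene-1-carboxylic acid | OC/C=C(\C)CCC1=C(C)CC[C@H]2[C@@](C)(C(=O)O)CCC[C@]12C | intermediate
25 | (1S,4aS,8aR)-5-[(3E)-5-acetoxy-3-methylpent-3-en-1-yl]-1,4a,6-trimethyl-1,2,3,4,4a,7,8,8a-octahydronaphthalene-1-carboxylic acid (15-acetoxylabda-8,13E-dien-19-oic acid) | CC(=O)OC/C=C(\C)CCC1=C(C)CC[C@H]2[C@@](C)(C(=O)O)CCC[C@]12C | target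

**Totals and risks**

Total step count: 17. Longest linear sequence: 12 steps (steps 1–4 and 10–17 from dimethyl 2-methylmalonate; the prenol branch, steps 5–7, 9 and 10–17, has the same length).

Steps most likely to fail:

Step 12. What may go wrong is loss of diastereofacial control in the Michael ring closure (cis ring fusion, or attack on the other enone face) and enolate scrambling in the alkoxide stage that lets the aldol closure start from C11. The fallback sets out from 16 and generates the C10 enolate regiospecifically, without external base, by chloride-induced dealkoxycarbonylation of the allyl ester (LiCl, DMPU, 120 °C; tandem dealkoxycarbonylation–Michael addition). The enolate born at C10 should close ring A at once. The Michael adduct 19 is then isolated and freed from diastereomers by chromatography, and ring B is closed separately with pyrrolidinium acetate in hot toluene, which comes back to the route at 20. This fallback makes no compound outside the list (F0).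

Step 14. What may go wrong is hydride delivery to C9 instead of C7 (transposition of the alkene to C7=C8), or ionisation of the side-chain allylic silyl ether followed by cation–olefin cyclisation onto C13=C14. The fallback sets out from 20: the enone carbonyl is converted with ethane-1,2-dithiol and Zn(OTf)2 in CH2Cl2 into the 1,3-dithiolane of 20 F1, which is desulfurised with acetone-deactivated Raney Ni in ethanol. Desulfurisation of dithioketals of conjugated enones is known to leave the alkene in place, and the sequence comes back at 22 without passing through 21.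

Step 2. What may go wrong is insufficient discrimination between the two enantiotopic ester groups (methyl against a primary alkyl chain at the prochiral carbon), or induction in the unwanted sense. The fallback sets out from 3: one ester group is hydrolysed with pig liver esterase (a serine carboxylesterase) in pH 7 phosphate buffer to the half-ester (2S)-2-(3-chloropropyl)-3-methoxy-2-methyl-3-oxopropanoic acid F2. Its enantiomeric purity is raised by crystallisation of a salt with a chiral amine, and the acid is reduced chemoselectively with BH3·SMe2, which comes back at 4.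

Further compounds
F0 | step 12 | none | none
F1 | step 14 | methyl (1S,4aS,8aR)-5-{(3E)-5-[(tert-butyldiphenylsilyl)oxy]-3-methylpent-3-en-1-yl}-1,4a,6-trimethyl-1,2,3,4,4a,7,8,8a-octahydronaphthalene-1-carboxylate 7,7-(ethane-1,2-diyl dithioketal) (1,3-dithiolane of 20) | CC(C)(C)[Si](c1ccccc1)(c1ccccc1)OC/C=C(\C)CCC1=C(C)C3(SCCS3)C[C@H]2[C@@](C)(C(=O)OC)CCC[C@]12C
F2 | step 2 | (2S)-2-(3-chloropropyl)-3-methoxy-2-methyl-3-oxopropanoic acid | COC(=O)[C@](C)(C(=O)O)CCCCl
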